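**Plan**
- Locants (target): 5-oxooxolane ring O1, C2 (quaternary, bears CO2H), C3, C4, C5 (C=O); C1' is the side-chain CH. Retrosynthetic cuts: the malate ester O–C(=O) bond at the chain end; the lactone O1–C5 bond; then C2–C3 and C4–C5 together, releasing ethylene and CO; last C2–C1' (aldol).
- Enabling feature: C2 carries both the ring oxygen O1 and a carboxyl group, so it is a captodative radical site. Pivalaldehyde can tie O1 and that carboxyl into a temporary 2-tert-butyl-1,3-dioxolan-4-one ring that stores the configuration of C2. A PhSe group on C2 serves as the radical trigger.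
- Forward order: C12 hydroxy acid, acyl oxazolidinone, glyoxylate syn-aldol (C2–C1'), dioxolanone, selenide, three-component coupling with ethylene and CO (C2–C3 and C4–C5). Hydrolysis then removes the acetal ring, Se and pivalate and closes the butanolide (O1–C5); the malate ester is made last.
- Stereochemistry: C2 and C1' come from the Evans syn-aldol with the (S)-4-benzyl auxiliary. C2 is stored in the acetal carbon and regenerated with retention in the key step. The malate centre comes from D-malic acid.

Key step: step 6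

**Step 1**
Reactants: 1 12-hydroxydodecanoic acid; 2 (S)-4-benzyl-1,3-oxazolidin-2-one
Product: 4 (S)-4-benzyl-3-[12-(pivaloyloxy)dodecanoyl]-1,3-oxazolidin-2-one, via mixed pivalic anhydride 3 (not isolated)
Conditions: PivCl (2.3 equiv), Et3N (4 equiv), THF, 0 °C to rt; then LiCl, 2 (1.2 equiv), rt
Reagents that add atoms: pivaloyl chloride CC(C)(C)C(=O)Cl
Why: One-pot O-acylation and mixed-anhydride N-acylation of the oxazolidinone (LiCl/Et3N variant): excess acid chloride should cap the primary alcohol and convert the acid into 3, whose unhindered carbonyl is then taken by the auxiliary; no stereocentre is formed.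

**Step 2**
Reactants: 4 (S)-4-benzyl-3-[12-(pivaloyloxy)dodecanoyl]-1,3-oxazolidin-2-one; 5 ethyl glyoxylate
Product: 8 ethyl (2S,3S)-3-{[(4S)-4-benzyl-2-oxo-1,3-oxazolidin-3-yl]carbonyl}-2-hydroxy-13-(pivaloyloxy)tridecanoate, via Z-boron enolate 6 (not isolated), via boron aldolate 7 (not isolated)
Conditions: Bu2BOTf, Et3N, CH2Cl2, 0 °C; 5 (freshly distilled), −78 to 0 °C; then H2O2, MeOH, pH 7 buffer, 0 °C
Reagents that add atoms: none
Why: Evans syn-aldol addition: enolate 6 should meet the aldehyde carbonyl of 5 in a closed chair (Zimmerman–Traxler) transition state on the enolate face away from the benzyl group of the (S)-auxiliary, which sets both new centres (the later C2 and C1') as S,S.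

**Step 3**
Reactants: 8 ethyl (2S,3S)-3-{[(4S)-4-benzyl-2-oxo-1,3-oxazolidin-3-yl]carbonyl}-2-hydroxy-13-(pivaloyloxy)tridecanoate
Product: 9 (2S,3S)-2-hydroxy-3-[10-(pivaloyloxy)decyl]butanedioic acid
Conditions: LiOH, H2O2, THF/H2O, 0 °C to rt; Na2SO3; then HCl to pH 2
Reagents that add atoms: hydrogen peroxide OO; lithium hydroxide [Li+].[OH-]
Why: Peroxide-assisted imide cleavage and saponification of the activated alpha-hydroxy ester should both run faster than attack on the hindered pivalate and touch neither stereocentre.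

**Step 4**
Reactants: 9 (2S,3S)-2-hydroxy-3-[10-(pivaloyloxy)decyl]butanedioic acid; 10 pivalaldehyde
Product: 11 (2S)-2-[(2S,4S)-2-tert-butyl-5-oxo-1,3-dioxolan-4-yl]-12-(pivaloyloxy)dodecanoic acid (tert-butyl cis to the side chain)
Conditions: 10 (excess), p-TsOH·H2O (cat.), H2SO4 (cat.), pentane/CH2Cl2, reflux, water separator
Reagents that add atoms: none
Why: Acid-catalysed acetalisation under thermodynamic control should engage the alpha-hydroxy acid unit in the five-membered dioxolanone rather than the beta-hydroxy acid in a six-membered ring, as malic acid itself does, and should set the new acetal centre cis to the side chain, which stores the configuration of the carbinol carbon.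

**Step 5**
Reactants: 11 (2S)-2-[(2S,4S)-2-tert-butyl-5-oxo-1,3-dioxolan-4-yl]-12-(pivaloyloxy)dodecanoic acid
Product: 13 (2R)-2-[(2R,4R)-2-tert-butyl-5-oxo-4-(phenylselanyl)-1,3-dioxolan-4-yl]-12-(pivaloyloxy)dodecanoic acid (PhSe trans to tert-butyl; the descriptors change only because Se outranks O), via dilithium dianion 12 (not isolated)
Conditions: LiN(SiMe3)2 (2.3 equiv), THF, −78 °C; PhSeBr, −78 to −40 °C; then 1 M HCl
Reagents that add atoms: phenylselenyl bromide Br[Se]c1ccccc1
Why: Enolate selenenylation: the carboxylate shields the side-chain CH from deprotonation, so the second equivalent of base removes the ring C–H, and dianion 12 should take PhSe on the face trans to tert-butyl; the configuration at this carbon does not matter because it becomes a radical in step 6.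

**Step 6**
Reactants: 13 (2R)-2-[(2R,4R)-2-tert-butyl-5-oxo-4-(phenylselanyl)-1,3-dioxolan-4-yl]-12-(pivaloyloxy)dodecanoic acid; 14 ethylene; 15 carbon monoxide
Product: 16 (2S)-2-{(2S,4S)-2-tert-butyl-5-oxo-4-[3-oxo-3-(phenylselanyl)propyl]-1,3-dioxolan-4-yl}-12-(pivaloyloxy)dodecanoic acid
Conditions: hν (Xe lamp, Pyrex), C2H4 (8 atm), CO (80 atm), C6H6 (0.02 M), 50 °C
Reagents that add atoms: none
Why: Proposed new method: light cleaves the weak C–Se bond of 13 to the planar captodative radical at C2 (flanked by ring oxygen and lactone carbonyl), which adds to ethylene (C2–C3), the unstabilised primary radical takes up CO (C4–C5), and the acyl radical abstracts PhSe from another molecule of 13, so that a chain runs and every atom of the three components ends in 16. The closest known reaction type is the photoinduced phenylselenyl group-transfer carbonylation of alpha-(phenylselanyl) esters, ketones and nitriles with 1-alkenes and CO to acyl selenides; new here are the tertiary O,Se-acetal precursor and ethylene, and the known allylation of 4-oxo-1,3-dioxolan-5-yl radicals by allylstannanes argues that this radical does add to an unactivated C=C bond. No ring is closed here: the five-membered lactone closes in step 7 by 5-exo-trig attack of the freed C2 hydroxyl on the new acyl carbon. The only new stereocentre, C2, is controlled by the tert-butyl group on the acetal carbon, which shields one face of the flat five-membered ring radical, so ethylene should enter trans to it, where H stood in 11 (net retention, self-regeneration of the stereocentre), while C1' is not involved. The step needs alkene before CO and one unit of each: the stabilised tertiary radical binds CO only reversibly, high CO pressure and high dilution of 13 favour CO capture by the primary radical over direct PhSe transfer and over a 1,5-hydrogen shift from the acetal C–H, and a modest ethylene pressure together with the easily broken C–Se bond of 13 should stop the acyl radical before a second ethylene enters. The medium is neutral and free of nucleophiles, so the carboxylic acid, the pivalate and the acylal ring should survive.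

**Step 7**
Reactants: 16 (2S)-2-{(2S,4S)-2-tert-butyl-5-oxo-4-[3-oxo-3-(phenylselanyl)propyl]-1,3-dioxolan-4-yl}-12-(pivaloyloxy)dodecanoic acid
Product: 18 (2S)-2-[(1S)-1-carboxy-11-hydroxyundecyl]-5-oxooxolane-2-carboxylic acid, via open-chain trilithium tricarboxylate 17 (not isolated)
Conditions: LiOH (excess), THF/H2O, 60 °C; Et2O wash; then 2 M HCl to pH 1, 45 °C
Reagents that add atoms: lithium hydroxide [Li+].[OH-]; water O
Why: Saponification of the acylal ring, selenoester and pivalate gives 17, in which neither centre is acidic or next to a leaving group, and acidification should drive gamma-lactonisation (5-exo-trig) of the tertiary hydroxyl onto the propanoate arm, the only unstrained ring available.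

**Step 8**
Reactants: 19 D-malic acid [(R)-2-hydroxybutanedioic acid]
Product: 20 (3R)-2,5-dioxooxolan-3-yl trifluoroacetate [(R)-2-(trifluoroacetoxy)succinic anhydride]
Conditions: (CF3CO)2O (neat), 0 °C to rt; evaporate
Reagents that add atoms: trifluoroacetic anhydride O=C(OC(=O)C(F)(F)F)C(F)(F)F
Why: O-acylation and cyclodehydration of a 1,4-diacid by a strong anhydride; the stereocentre takes no part.

**Step 9**
Reactants: 18 (2S)-2-[(1S)-1-carboxy-11-hydroxyundecyl]-5-oxooxolane-2-carboxylic acid; 20 (3R)-2,5-dioxooxolan-3-yl trifluoroacetate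
Product: 22 (2S)-2-[(1S)-1-carboxy-11-{[(2R)-3-carboxy-2-hydroxypropanoyl]oxy}undecyl]-5-oxooxolane-2-carboxylic acid (target), via O-trifluoroacetyl ester 21 (not isolated)
Conditions: 20 (3 equiv), THF, rt to 40 °C; then H2O, rt
Reagents that add atoms: none
Why: Regioselective alcoholysis of an unsymmetrical cyclic anhydride: the only hydroxyl of 18 should attack the carbonyl next to the electron-withdrawing trifluoroacetoxy group, as in the known preparation of malic acid 1-monoesters, the labile trifluoroacetate of 21 falls off in water, and without base the carboxyl groups stay spectators and no centre is at risk.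

**Compound list**
1 | 12-hydroxydodecanoic acid | OCCCCCCCCCCCC(=O)O | starting material
2 | (S)-4-benzyl-1,3-oxazolidin-2-one | O=C1N[C@@H](Cc2ccccc2)CO1 | starting material
3 | 12-(pivaloyloxy)dodecanoic pivalic anhydride | CC(C)(C)C(=O)OCCCCCCCCCCCC(=O)OC(=O)C(C)(C)C | intermediate
4 | (S)-4-benzyl-3-[12-(pivaloyloxy)dodecanoyl]-1,3-oxazolidin-2-one | CC(C)(C)C(=O)OCCCCCCCCCCCC(=O)N1[C@@H](Cc2ccccc2)COC1=O | intermediate
5 | ethyl glyoxylate | CCOC(=O)C=O | starting material
6 | Z-dibutylboron enolate of 4 | CCCCB(CCCC)O/C(=C\CCCCCCCCCCOC(=O)C(C)(C)C)N1[C@@H](Cc2ccccc2)COC1=O | intermediate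
7 | O-dibutylboryl aldolate of 8 | CC(C)(C)C(=O)OCCCCCCCCCC[C@H](C(=O)N1[C@@H](Cc2ccccc2)COC1=O)[C@H](OB(CCCC)CCCC)C(=O)OCC | intermediate
8 | ethyl (2S,3S)-3-{[(4S)-4-benzyl-2-oxo-1,3-oxazolidin-3-yl]carbonyl}-2-hydroxy-13-(pivaloyloxy)tridecanoate | CC(C)(C)C(=O)OCCCCCCCCCC[C@H](C(=O)N1[C@@H](Cc2ccccc2)COC1=O)[C@H](O)C(=O)OCC | intermediate
9 | (2S,3S)-2-hydroxy-3-[10-(pivaloyloxy)decyl]butanedioic acid | CC(C)(C)C(=O)OCCCCCCCCCC[C@H](C(=O)O)[C@H](O)C(=O)O | intermediate
10 | pivalaldehyde | CC(C)(C)C=O | starting material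
11 | (2S)-2-[(2S,4S)-2-tert-butyl-5-oxo-1,3-dioxolan-4-yl]-12-(pivaloyloxy)dodecanoic acid | CC(C)(C)C(=O)OCCCCCCCCCC[C@H](C(=O)O)[C@@H]1O[C@H](C(C)(C)C)OC1=O | intermediate
12 | dilithium carboxylate/ring enolate of 11 | CC(C)(C)C(=O)OCCCCCCCCCC[C@H](C(=O)[O-])C1=C([O-])O[C@@H](C(C)(C)C)O1.[Li+].[Li+] | intermediate
13 | (2R)-2-[(2R,4R)-2-tert-butyl-5-oxo-4-(phenylselanyl)-1,3-dioxolan-4-yl]-12-(pivaloyloxy)dodecanoic acid | CC(C)(C)C(=O)OCCCCCCCCCC[C@H](C(=O)O)[C@]1([Se]c2ccccc2)O[C@H](C(C)(C)C)OC1=O | intermediate
14 | ethylene | C=C | starting material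
15 | carbon monoxide | [C-]#[O+] | starting material
16 | (2S)-2-{(2S,4S)-2-tert-butyl-5-oxo-4-[3-oxo-3-(phenylselanyl)propyl]-1,3-dioxolan-4-yl}-12-(pivaloyloxy)dodecanoic acid | CC(C)(C)C(=O)OCCCCCCCCCC[C@H](C(=O)O)[C@]1(CCC(=O)[Se]c2ccccc2)O[C@H](C(C)(C)C)OC1=O | intermediate
17 | trilithium (3S,4S)-3,14-dihydroxytetradecane-1,3,4-tricarboxylate | OCCCCCCCCCC[C@H](C(=O)[O-])[C@@](O)(CCC(=O)[O-])C(=O)[O-].[Li+].[Li+].[Li+] | intermediate
18 | (2S)-2-[(1S)-1-carboxy-11-hydroxyundecyl]-5-oxooxolane-2-carboxylic acid | OCCCCCCCCCC[C@H](C(=O)O)[C@]1(C(=O)O)CCC(=O)O1 | intermediate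
19 | D-malic acid | O=C(O)C[C@@H](O)C(=O)O | starting material
20 | (3R)-2,5-dioxooxolan-3-yl trifluoroacetate | O=C1C[C@@H](OC(=O)C(F)(F)F)C(=O)O1 | intermediate
21 | O-trifluoroacetyl derivative of 22 | O=C(O)C[C@@H](OC(=O)C(F)(F)F)C(=O)OCCCCCCCCCC[C@H](C(=O)O)[C@]1(C(=O)O)CCC(=O)O1 | intermediate
22 | (2S)-2-[(1S)-1-carboxy-11-{[(2R)-3-carboxy-2-hydroxypropanoyl]oxy}undecyl]-5-oxooxolane-2-carboxylic acid | O=C(O)C[C@@H](O)C(=O)OCCCCCCCCCC[C@H](C(=O)O)[C@]1(C(=O)O)CCC(=O)O1 | target

Total step count: 9. Longest linear sequence: 8 steps (steps 1 to 7 and step 9).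

**Steps most likely to fail**

**Step 6.**
- What may go wrong:
  - The stabilised tertiary radical may add to ethylene too slowly, so that 13 is only recycled or is lost by disproportionation toward the side-chain CH.
  - PhSe transfer may outrun CO capture.
  - The acyl radical may take up further ethylene and CO.
- Fallback (known chemistry, bonds made one after the other): it sets out from 11 and comes back at 18.
  - Dianion 12 is made as in step 5 and alkylated with allyl bromide, trans to tert-butyl, to give the allyl dioxolanone acid F1.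
  - Hydroboration with 9-BBN and oxidation with NaBO3 gives the hydroxypropyl dioxolanone acid F2.
  - Oxidation with TEMPO/PhI(OAc)2 in MeCN/H2O gives the carboxyethyl dioxolanone acid F3.
  - The conditions of step 7 convert F3 into 18.

**Step 9.**
- What may go wrong:
  - Acyl exchange between the free carboxyl groups of 18 and the anhydride may lead to oligomeric esters.
  - Trifluoroacetyl may be transferred to the alcohol.
  - Attack may occur partly at the wrong anhydride carbonyl.
- Fallback: it sets out from 18 and 19 and comes back at 22.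
  - From 18, carboxylate alkylation (BnBr, KHCO3, DMF) gives the dibenzyl ester alcohol F4.
  - From 19, 2,2-dimethoxypropane with p-TsOH gives the D-malic acid acetonide F5, in which only the 4-carboxyl is free.
  - BnBr/Et3N gives the acetonide benzyl ester F6, and aqueous AcOH gives the 4-benzyl (R)-malate F7, in which only the 1-carboxyl is free.
  - Mitsunobu esterification of F4 with F7 (PPh3, DIAD, THF) gives the tribenzyl ester F8.
  - Hydrogenolysis (H2, Pd/C, EtOAc) gives 22.

**Step 5.**
- What may go wrong:
  - Deprotonation of the hindered ring C–H may be incomplete.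
  - Deprotonation at the side-chain CH may be followed by beta-elimination of the ring oxygen.
  - Capture of PhSe at the crowded enolate carbon may be sluggish.
- Fallback: it sets out from 11 and comes back at 13.
  - Free-radical bromination of the ring C–H (NBS, hν, PhCF3, reflux) gives the bromo dioxolanone acid F9.
  - Ionic substitution with PhSeH (CH2Cl2, −20 °C) gives 13.

**Further compounds**
F1 | step 6 | (2S)-2-[(2S,4S)-2-tert-butyl-5-oxo-4-(prop-2-en-1-yl)-1,3-dioxolan-4-yl]-12-(pivaloyloxy)dodecanoic acid | CC(C)(C)C(=O)OCCCCCCCCCC[C@H](C(=O)O)[C@]1(CC=C)O[C@H](C(C)(C)C)OC1=O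
F2 | step 6 | (2S)-2-[(2S,4S)-2-tert-butyl-4-(3-hydroxypropyl)-5-oxo-1,3-dioxolan-4-yl]-12-(pivaloyloxy)dodecanoic acid | CC(C)(C)C(=O)OCCCCCCCCCC[C@H](C(=O)O)[C@]1(CCCO)O[C@H](C(C)(C)C)OC1=O
F3 | step 6 | (2S)-2-[(2S,4S)-2-tert-butyl-4-(2-carboxyethyl)-5-oxo-1,3-dioxolan-4-yl]-12-(pivaloyloxy)dodecanoic acid | CC(C)(C)C(=O)OCCCCCCCCCC[C@H](C(=O)O)[C@]1(CCC(=O)O)O[C@H](C(C)(C)C)OC1=O
F4 | step 9 | benzyl (2S)-2-[(1S)-1-(benzyloxycarbonyl)-11-hydroxyundecyl]-5-oxooxolane-2-carboxylate | OCCCCCCCCCC[C@H](C(=O)OCc1ccccc1)[C@]2(C(=O)OCc3ccccc3)CCC(=O)O2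
F5 | step 9 | 2-[(4R)-2,2-dimethyl-5-oxo-1,3-dioxolan-4-yl]acetic acid | O=C(O)C[C@H]1OC(C)(C)OC1=O
F6 | step 9 | benzyl 2-[(4R)-2,2-dimethyl-5-oxo-1,3-dioxolan-4-yl]acetate | O=C(C[C@H]1OC(C)(C)OC1=O)OCc2ccccc2
F7 | step 9 | (2R)-4-(benzyloxy)-2-hydroxy-4-oxobutanoic acid | O=C(C[C@@H](O)C(=O)O)OCc1ccccc1
F8 | step 9 | tribenzyl ester of 22 | O=C(C[C@@H](O)C(=O)OCCCCCCCCCC[C@H](C(=O)OCc1ccccc1)[C@]2(C(=O)OCc3ccccc3)CCC(=O)O2)OCc4ccccc4
F9 | step 5 | (2R)-2-[(2R,4R)-4-bromo-2-tert-butyl-5-oxo-1,3-dioxolan-4-yl]-12-(pivaloyloxy)dodecanoic acid (Br trans to tert-butyl) | CC(C)(C)C(=O)OCCCCCCCCCC[C@H](C(=O)O)[C@]1(Br)O[C@H](C(C)(C)C)OC1=O
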